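The cyclohexane (ring atoms numbered as in the target, C1 carrying the side chain) is cut at C2–C3 (CMe2–CHBr) and C5–C6 (CHBr–C(=CH2)) into 3-methylbutan-2-one (C6, C1, C2 and both methyls) and methyl acrylate (C3, C4, C5). A one-pot Michael–Claisen [3+3] annulation joins them to 4,4-dimethylcyclohexane-1,3-dione. It exploits the gem-dimethyl carbon C2 as a tertiary enolate carbon and the 1,3-relationship of C1 and C5, which both emerge as carbonyls: C1 later takes the side chain by asymmetric conjugate addition, C5 becomes the allylic bromide, C6 the methylene-bearing carbon, and C3 is oxygenated and brominated afterwards.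

Key step: step 1

Assumption: (S)-(+)-linalool of high enantiomeric purity is taken as a commercial starting material; it supplies the side-chain carbinol stereocentre unchanged.

Step 1
Reactants: 1 3-methylbutan-2-one; 2 methyl acrylate
Product: 4 4,4-dimethylcyclohexane-1,3-dione, via keto ester 3 (not isolated)
Conditions: t-BuOK, THF, 0 → 60 °C (1 in excess, slow addition of 2); then 2 M HCl
Reagents that add atoms: none
Why: The thermodynamic (tertiary) potassium enolate of 1 adds to the β-carbon of 2 (Michael addition, forming C2–C3), and keto ester 3 then enolises at its methyl group and closes onto the ester carbonyl in a Claisen (Dieckmann-type) condensation that forms C5–C6. This is the classical Michael–Claisen [3+3] route to 4-substituted cyclohexane-1,3-diones. The ring closes in a 6-(enolexo)-exo-trig mode. No stereocentre is created, since 4 is achiral. The step needs the regioselectivity Michael-at-isopropyl and Claisen-at-methyl, which is secured because only this pairing ends in an enolisable 1,3-dione that is drained irreversibly as its potassium salt, the reverse pairing requiring a Claisen closure at a tertiary carbon. Over-addition of acrylate is held back by the excess of ketone and the slow addition of 2.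

Step 2
Reactants: 4 4,4-dimethylcyclohexane-1,3-dione
Product: 5 6,6-dimethyl-3-(2-methylpropoxy)cyclohex-2-en-1-one
Conditions: 2-methylpropan-1-ol, p-TsOH (cat.), toluene, reflux, Dean–Stark
Reagents that add atoms: 2-methylpropan-1-ol CC(C)CO
Why: Acid-catalysed vinylogous ester formation should take place at the less hindered carbonyl (C5), leaving the ketone next to the gem-dimethyl carbon (C1) free; no stereocentre is formed.

Step 3
Reactants: 5 6,6-dimethyl-3-(2-methylpropoxy)cyclohex-2-en-1-one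
Product: 7 4,4-dimethylcyclohex-2-en-1-one, via allylic alcohol 6 (not isolated)
Conditions: LiAlH4, Et2O, 0 °C; then 2 M HCl, rt
Reagents that add atoms: none
Why: Stork–Danheiser reductive transposition: 1,2-hydride addition to the C1 ketone, then acid hydrolysis of the enol ether with loss of water, should unveil the C5 ketone with C1 as the enone β-carbon.

Step 4
Reactants: 8 (S)-linalool
Product: 9 {[(3S)-3,7-dimethylocta-1,6-dien-3-yl]oxy}triethylsilane
Conditions: TESOTf, 2,6-lutidine, CH2Cl2, −78 → 0 °C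
Reagents that add atoms: triethylsilyl trifluoromethanesulfonate CC[Si](CC)(CC)OS(=O)(=O)C(F)(F)F
Why: Silylation of the hindered tertiary alcohol with the silyl triflate protects it for the organometallic steps and leaves the carbinol stereocentre untouched.

Step 5
Reactants: 9 {[(3S)-3,7-dimethylocta-1,6-dien-3-yl]oxy}triethylsilane
Product: 10 (4S)-4-methyl-4-[(triethylsilyl)oxy]hex-5-enal
Conditions: O3 (1.0 equiv), pyridine, CH2Cl2, −78 °C; then Me2S, −78 °C → rt
Reagents that add atoms: ozone [O-][O+]=O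
Why: Chemoselective ozonolysis: the electron-rich trisubstituted alkene should react much faster than the monosubstituted vinyl group.

Step 6
Reactants: 10 (4S)-4-methyl-4-[(triethylsilyl)oxy]hex-5-enal
Product: 11 (4S)-4-methyl-4-[(triethylsilyl)oxy]hex-5-enoic acid
Conditions: NaClO2, NaH2PO4, 2-methylbut-2-ene, t-BuOH/H2O, 0 °C → rt
Reagents that add atoms: sodium chlorite [Na+].[O-]Cl=O
Why: Pinnick oxidation of the aldehyde; the silyl ether and the vinyl group should be inert once hypochlorous acid is scavenged.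

Step 7
Reactants: 11 (4S)-4-methyl-4-[(triethylsilyl)oxy]hex-5-enoic acid
Product: 13 {[(3S)-5-iodo-3-methylpent-1-en-3-yl]oxy}triethylsilane, via thiohydroxamate ester 12 (not isolated)
Conditions: 1-hydroxypyridine-2(1H)-thione, DCC, DMAP (cat.), CH2Cl2, rt, dark; then CHI3, toluene, hν (tungsten lamp), 80 °C
Reagents that add atoms: 1-hydroxypyridine-2(1H)-thione On1ccccc1=S (its atoms stay in 12 only); iodoform IC(I)I
Why: Barton decarboxylative iodination: the thiohydroxamate ester should fragment on irradiation to a primary alkyl radical that abstracts iodine from iodoform, shortening the chain by one carbon.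

Step 8
Reactants: 7 4,4-dimethylcyclohex-2-en-1-one; 13 {[(3S)-5-iodo-3-methylpent-1-en-3-yl]oxy}triethylsilane
Product: 16 (2S,3R)-2-[(dimethylamino)methyl]-4,4-dimethyl-3-{(3S)-3-methyl-3-[(triethylsilyl)oxy]pent-4-en-1-yl}cyclohexan-1-one, via Grignard reagent 14 (not isolated), via magnesium enolate 15 (not isolated)
Conditions: 13, Mg, Et2O, rt; then 7, CuBr·SMe2 (5 mol %), (R)-1-[(Sp)-2-(diphenylphosphino)ferrocenyl]ethyldicyclohexylphosphine (6 mol %; or its enantiomer, whichever delivers the 3R ketone), t-BuOMe, −75 °C; then CH2=NMe2+ I−, THF, −75 → 0 °C; aq NH4Cl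
Reagents that add atoms: magnesium [Mg] (in 14 and 15 only); N,N-dimethylmethylideneammonium iodide (Eschenmoser's salt) C=[N+](C)C.[I-]
Why: Copper-catalysed asymmetric conjugate addition of Grignard reagent 14 to the neopentyl β-carbon of 7, in which the chiral ferrocenyl diphosphine selects the enone face and so sets ring carbon C1, is followed by Mannich trapping of magnesium enolate 15 with Eschenmoser's salt anti to the new substituent; this installs the future methylene carbon on C6 and blocks that α-position (its configuration is lost later).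

Step 9
Reactants: 16 (2S,3R)-2-[(dimethylamino)methyl]-4,4-dimethyl-3-{(3S)-3-methyl-3-[(triethylsilyl)oxy]pent-4-en-1-yl}cyclohexan-1-one
Product: 17 (5R,6S)-6-[(dimethylamino)methyl]-4,4-dimethyl-5-{(3S)-3-methyl-3-[(triethylsilyl)oxy]pent-4-en-1-yl}cyclohex-2-en-1-one
Conditions: LDA, THF, −78 °C; then PhS(Cl)=N-t-Bu, −78 °C
Reagents that add atoms: none
Why: Kinetic deprotonation at the only α-methylene (C4) and Mukaiyama dehydrogenation with the sulfinimidoyl chloride should give the C3=C4 enone without touching the C1 stereocentre.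

Step 10
Reactants: 17 (5R,6S)-6-[(dimethylamino)methyl]-4,4-dimethyl-5-{(3S)-3-methyl-3-[(triethylsilyl)oxy]pent-4-en-1-yl}cyclohex-2-en-1-one
Product: 19 (2S,3R,5R)-2-[(dimethylamino)methyl]-5-hydroxy-4,4-dimethyl-3-{(3S)-3-methyl-3-[(triethylsilyl)oxy]pent-4-en-1-yl}cyclohexan-1-one, via pinacolboronate 18 (not isolated)
Conditions: B2pin2, CuCl (5 mol %), DPEphos (5 mol %), NaOt-Bu (10 mol %), MeOH (2 equiv), THF, rt; then NaBO3·4H2O, THF/H2O, 0 °C → rt
Reagents that add atoms: bis(pinacolato)diboron CC1(C)OB(OC1(C)C)B1OC(C)(C)C(C)(C)O1 (boron in 18 only); sodium perborate [Na+].[O-]OB=O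
Why: Copper-catalysed conjugate borylation should place boron on C3 by axial attack anti to the C1 substituent (the usual 3,5-trans addition to a 5-substituted cyclohexenone), and perborate oxidation with retention then gives the axial C3 alcohol trans to the side chain.

Step 11
Reactants: 19 (2S,3R,5R)-2-[(dimethylamino)methyl]-5-hydroxy-4,4-dimethyl-3-{(3S)-3-methyl-3-[(triethylsilyl)oxy]pent-4-en-1-yl}cyclohexan-1-one
Product: 21 (3S,5R)-5-hydroxy-4,4-dimethyl-2-methylidene-3-{(3S)-3-methyl-3-[(triethylsilyl)oxy]pent-4-en-1-yl}cyclohexan-1-one, via trimethylammonium iodide 20 (not isolated)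
Conditions: MeI, Et2O, rt; then NaHCO3, CH2Cl2/H2O, rt
Reagents that add atoms: iodomethane CI (methyl group in 20 only)
Why: Quaternisation of the Mannich base and mild-base β-elimination (Hofmann-type, E1cB) should unveil the exocyclic methylene on C6, erasing the C6 stereocentre.

Step 12
Reactants: 21 (3S,5R)-5-hydroxy-4,4-dimethyl-2-methylidene-3-{(3S)-3-methyl-3-[(triethylsilyl)oxy]pent-4-en-1-yl}cyclohexan-1-one
Product: 22 (1R,3R,5S)-4,4-dimethyl-6-methylidene-5-{(3S)-3-methyl-3-[(triethylsilyl)oxy]pent-4-en-1-yl}cyclohexane-1,3-diol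
Conditions: Me4NBH(OAc)3, MeCN/AcOH, −30 °C
Reagents that add atoms: none
Why: Evans–Saksena directed reduction: the axial C3 hydroxyl binds boron and delivers hydride to the same face of the C5 carbonyl, which should give the anti-1,3-diol with the new C5 hydroxyl equatorial and cis to the side chain.

Step 13
Reactants: 22 (1R,3R,5S)-4,4-dimethyl-6-methylidene-5-{(3S)-3-methyl-3-[(triethylsilyl)oxy]pent-4-en-1-yl}cyclohexane-1,3-diol
Product: 23 {[(3S)-5-[(1S,3S,5S)-3,5-dibromo-2,2-dimethyl-6-methylidenecyclohexyl]-3-methylpent-1-en-3-yl]oxy}triethylsilane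
Conditions: CBr4 (4 equiv), PPh3 (4 equiv), CH2Cl2, −20 °C → rt
Reagents that add atoms: tetrabromomethane BrC(Br)(Br)Br
Why: Appel reaction at both carbinols with inversion (SN2 on the alkoxyphosphonium ions): the equatorial allylic C5 alcohol should give the axial bromide and the axial neopentyl C3 alcohol the equatorial bromide, which sets the anti-1,3-dibromide of the target.

Step 14
Reactants: 23 {[(3S)-5-[(1S,3S,5S)-3,5-dibromo-2,2-dimethyl-6-methylidenecyclohexyl]-3-methylpent-1-en-3-yl]oxy}triethylsilane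
Product: 24 (3S)-5-[(1S,3S,5S)-3,5-dibromo-2,2-dimethyl-6-methylidenecyclohexyl]-3-methylpent-1-en-3-ol
Conditions: HF·pyridine, pyridine, THF, 0 °C
Reagents that add atoms: none
Why: Buffered fluoride should cleave the tertiary triethylsilyl ether while leaving the allylic and neopentyl bromides untouched.

Compound list
1 | 3-methylbutan-2-one | CC(=O)C(C)C | starting material
2 | methyl acrylate | C=CC(=O)OC | starting material
3 | methyl 4,4-dimethyl-5-oxohexanoate | CC(=O)C(C)(C)CCC(=O)OC | intermediate (not isolated)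
4 | 4,4-dimethylcyclohexane-1,3-dione | CC1(C)CCC(=O)CC1=O | intermediate
5 | 6,6-dimethyl-3-(2-methylpropoxy)cyclohex-2-en-1-one | CC(C)COC1=CC(=O)C(C)(C)CC1 | intermediate
6 | 6,6-dimethyl-3-(2-methylpropoxy)cyclohex-2-en-1-ol (racemic) | CC(C)COC1=CC(O)C(C)(C)CC1 | intermediate (not isolated)
7 | 4,4-dimethylcyclohex-2-en-1-one | CC1(C)CCC(=O)C=C1 | intermediate
8 | (S)-linalool, (3S)-3,7-dimethylocta-1,6-dien-3-ol | C=C[C@@](C)(O)CCC=C(C)C | starting material
9 | {[(3S)-3,7-dimethylocta-1,6-dien-3-yl]oxy}triethylsilane | C=C[C@@](C)(O[Si](CC)(CC)CC)CCC=C(C)C | intermediate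
10 | (4S)-4-methyl-4-[(triethylsilyl)oxy]hex-5-enal | C=C[C@@](C)(O[Si](CC)(CC)CC)CCC=O | intermediate
11 | (4S)-4-methyl-4-[(triethylsilyl)oxy]hex-5-enoic acid | C=C[C@@](C)(O[Si](CC)(CC)CC)CCC(=O)O | intermediate
12 | 2-thioxopyridin-1(2H)-yl (4S)-4-methyl-4-[(triethylsilyl)oxy]hex-5-enoate | C=C[C@@](C)(O[Si](CC)(CC)CC)CCC(=O)On1ccccc1=S | intermediate (not isolated)
13 | {[(3S)-5-iodo-3-methylpent-1-en-3-yl]oxy}triethylsilane | C=C[C@@](C)(O[Si](CC)(CC)CC)CCI | intermediate
14 | iodo{(3S)-3-methyl-3-[(triethylsilyl)oxy]pent-4-en-1-yl}magnesium | C=C[C@@](C)(O[Si](CC)(CC)CC)CC[Mg]I | intermediate (not isolated)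
15 | iodomagnesium (3R)-4,4-dimethyl-3-{(3S)-3-methyl-3-[(triethylsilyl)oxy]pent-4-en-1-yl}cyclohex-1-en-1-olate | C=C[C@@](C)(O[Si](CC)(CC)CC)CC[C@@H]1C=C(O[Mg]I)CCC1(C)C | intermediate (not isolated)
16 | (2S,3R)-2-[(dimethylamino)methyl]-4,4-dimethyl-3-{(3S)-3-methyl-3-[(triethylsilyl)oxy]pent-4-en-1-yl}cyclohexan-1-one | C=C[C@@](C)(O[Si](CC)(CC)CC)CC[C@@H]1[C@@H](CN(C)C)C(=O)CCC1(C)C | intermediate
17 | (5R,6S)-6-[(dimethylamino)methyl]-4,4-dimethyl-5-{(3S)-3-methyl-3-[(triethylsilyl)oxy]pent-4-en-1-yl}cyclohex-2-en-1-one | C=C[C@@](C)(O[Si](CC)(CC)CC)CC[C@@H]1[C@@H](CN(C)C)C(=O)C=CC1(C)C | intermediate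
18 | (2S,3R,5R)-2-[(dimethylamino)methyl]-4,4-dimethyl-3-{(3S)-3-methyl-3-[(triethylsilyl)oxy]pent-4-en-1-yl}-5-(4,4,5,5-tetramethyl-1,3,2-dioxaborolan-2-yl)cyclohexan-1-one | C=C[C@@](C)(O[Si](CC)(CC)CC)CC[C@@H]1[C@@H](CN(C)C)C(=O)C[C@@H](B2OC(C)(C)C(C)(C)O2)C1(C)C | intermediate (not isolated)
19 | (2S,3R,5R)-2-[(dimethylamino)methyl]-5-hydroxy-4,4-dimethyl-3-{(3S)-3-methyl-3-[(triethylsilyl)oxy]pent-4-en-1-yl}cyclohexan-1-one | C=C[C@@](C)(O[Si](CC)(CC)CC)CC[C@@H]1[C@@H](CN(C)C)C(=O)C[C@@H](O)C1(C)C | intermediate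
20 | 1-[(1S,2R,4R)-4-hydroxy-3,3-dimethyl-2-{(3S)-3-methyl-3-[(triethylsilyl)oxy]pent-4-en-1-yl}-6-oxocyclohexyl]-N,N,N-trimethylmethanaminium iodide | C=C[C@@](C)(O[Si](CC)(CC)CC)CC[C@@H]1[C@@H](C[N+](C)(C)C)C(=O)C[C@@H](O)C1(C)C.[I-] | intermediate (not isolated)
21 | (3S,5R)-5-hydroxy-4,4-dimethyl-2-methylidene-3-{(3S)-3-methyl-3-[(triethylsilyl)oxy]pent-4-en-1-yl}cyclohexan-1-one | C=C[C@@](C)(O[Si](CC)(CC)CC)CC[C@@H]1C(=C)C(=O)C[C@@H](O)C1(C)C | intermediate
22 | (1R,3R,5S)-4,4-dimethyl-6-methylidene-5-{(3S)-3-methyl-3-[(triethylsilyl)oxy]pent-4-en-1-yl}cyclohexane-1,3-diol | C=C[C@@](C)(O[Si](CC)(CC)CC)CC[C@@H]1C(=C)[C@H](O)C[C@@H](O)C1(C)C | intermediate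
23 | {[(3S)-5-[(1S,3S,5S)-3,5-dibromo-2,2-dimethyl-6-methylidenecyclohexyl]-3-methylpent-1-en-3-yl]oxy}triethylsilane | C=C[C@@](C)(O[Si](CC)(CC)CC)CC[C@@H]1C(=C)[C@@H](Br)C[C@H](Br)C1(C)C | intermediate
24 | (3S)-5-[(1S,3S,5S)-3,5-dibromo-2,2-dimethyl-6-methylidenecyclohexyl]-3-methylpent-1-en-3-ol | C=C[C@@](C)(O)CC[C@@H]1C(=C)[C@@H](Br)C[C@H](Br)C1(C)C | target

Total step count: 14. Longest linear sequence: 11 steps (steps 4 to 14, from 8); the ring branch (steps 1 to 3, then 8 to 14) has 10.

Steps most likely to fail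

1. Step 13. The displacement at the axial neopentyl C3 carbinol needs bromide to enter equatorially beside the gem-dimethyl group, so elimination towards C4 or methyl migration may outrun substitution; the allylic C5 centre may also suffer allylic transposition. The fallback sets out from 22 and returns at 23. Selective acetylation (Ac2O, pyridine, −20 °C) of the equatorial allylic hydroxyl should give the monoacetate of 22 at the allylic oxygen, F1. The remaining axial hydroxyl is converted with ClCH2SO2Cl and pyridine into the chloromethanesulfonate F2. Displacement with LiBr in DMF then gives, with inversion, the bromo acetate F3. K2CO3 in MeOH frees the bromo alcohol F4, and a single Appel reaction at the allylic carbinol gives 23.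

2. Step 9. Deprotonation on the substituted side or amine-directed enolisation may expel dimethylamide from the β-amino ketone before dehydrogenation, and over-oxidation is possible. The fallback sets out from 16 and returns at 17 without a new compound: direct aerobic dehydrogenation with Pd(O2CCF3)2 and DMSO under O2 in AcOH, where the amine is protonated and no strong base is present.

3. Step 8. Addition to the β-carbon next to the quaternary centre may be slow, face selection by the catalyst may be poor, and Mannich trapping of the enolate may be incomplete. The fallback sets out from 5 and 13 and returns at 16. Lithiation of 13 (t-BuLi, Et2O, −78 °C), 1,2-addition to the ketone of 5 and acid hydrolysis (Stork–Danheiser alkylative transposition) should give the 3-substituted enone F5. Catalyst-controlled conjugate reduction (Cu(OAc)2, (S)-DTBM-SEGPHOS or its enantiomer, (EtO)2MeSiH) then sets C1 and gives the silyl enol ether F6. Mukaiyama–Mannich reaction of F6 with Eschenmoser's salt gives 16.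

Further compounds
F1 | step 13 | (1R,3S,5R)-5-hydroxy-4,4-dimethyl-2-methylidene-3-{(3S)-3-methyl-3-[(triethylsilyl)oxy]pent-4-en-1-yl}cyclohexyl acetate | C=C[C@@](C)(O[Si](CC)(CC)CC)CC[C@@H]1C(=C)[C@H](OC(C)=O)C[C@@H](O)C1(C)C
F2 | step 13 | (1R,3S,5R)-5-{[(chloromethyl)sulfonyl]oxy}-4,4-dimethyl-2-methylidene-3-{(3S)-3-methyl-3-[(triethylsilyl)oxy]pent-4-en-1-yl}cyclohexyl acetate | C=C[C@@](C)(O[Si](CC)(CC)CC)CC[C@@H]1C(=C)[C@H](OC(C)=O)C[C@@H](OS(=O)(=O)CCl)C1(C)C
F3 | step 13 | (1R,3R,5S)-5-bromo-4,4-dimethyl-2-methylidene-3-{(3S)-3-methyl-3-[(triethylsilyl)oxy]pent-4-en-1-yl}cyclohexyl acetate | C=C[C@@](C)(O[Si](CC)(CC)CC)CC[C@@H]1C(=C)[C@H](OC(C)=O)C[C@H](Br)C1(C)C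
F4 | step 13 | (1R,3R,5S)-5-bromo-4,4-dimethyl-2-methylidene-3-{(3S)-3-methyl-3-[(triethylsilyl)oxy]pent-4-en-1-yl}cyclohexan-1-ol | C=C[C@@](C)(O[Si](CC)(CC)CC)CC[C@@H]1C(=C)[C@H](O)C[C@H](Br)C1(C)C
F0 | step 9 | none | none
F5 | step 8 | 4,4-dimethyl-3-{(3S)-3-methyl-3-[(triethylsilyl)oxy]pent-4-en-1-yl}cyclohex-2-en-1-one | C=C[C@@](C)(O[Si](CC)(CC)CC)CCC1=CC(=O)CCC1(C)C
F6 | step 8 | diethoxy(methyl){[(3R)-4,4-dimethyl-3-{(3S)-3-methyl-3-[(triethylsilyl)oxy]pent-4-en-1-yl}cyclohex-1-en-1-yl]oxy}silane | C=C[C@@](C)(O[Si](CC)(CC)CC)CC[C@@H]1C=C(O[Si](C)(OCC)OCC)CCC1(C)C
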